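The numbers in the tables are calculated from invented constants.

**Slow end.** The slowness of the late readings struck me when you asked for a quick number on this flask: in the epsilon run, the same flask followed so far, left-handed product moved from 24 % at 4.00 d to 25 % at 5.00 d, a step inside the scatter of 2 percentage points.

in all of them: left-handed substrate 0.53 M; right-handed substrate 0.53 M
- epsilon: coupling partner 0.53 M; temperature 25 °C; the very flask that is asked about, followed so far
- eta: coupling partner 0.53 M; temperature 20 °C; run made earlier
- flask: coupling partner 0.530 M; temperature 25 °C; time 8.0 d

- epsilon (time / d: left-handed product / %, left-handed substrate / %): 0.333: 10, 39; 0.833: 19, 38; 1.67: 21, 32; 2.50: 20, 35; 4.00: 24, 32; 5.00: 25, 32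
- eta (time / d: left-handed product / %, left-handed substrate / %): 0.333: 11, 42; 0.833: 13, 39; 1.67: 18, 33; 2.50: 24, 34; 4.00: 24, 31; 5.00: 27, 33

(readings scatter by 2 percentage points)

- alder: at 8.0 d take out 90 % of the left-handed product then present, then wait 8.0 d
- larch: change nothing and wait 8.0 d more
- ash: at 8.0 d raise the temperature by 10 K, then wait 8.0 d
- cedar: at 8.0 d add coupling partner, 100 % of the amount charged, then wait 8.0 d

- coupling partner is single-handed; left-handed substrate and right-handed substrate are mirror images of each other, charged as a racemate, each of them at the stated concentration
- what is taken out of left-handed product is counted as made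
- additions bring no volume worth counting
- the handed part of coupling partner does not stay in what it makes, so the products of the two hands are mirror images too

- left-handed product, in percent of the left-handed substrate and right-handed substrate together first charged, at 8.0 d
- which option adds most left-handed product ("none" when 2 percentage points or less is all one gets) (alder / larch / ash / cedar / none)
- left-handed product present, with what was taken out counted in, in percent of the left-handed substrate and right-handed substrate together first charged, after alder
- left-handed product present, with what was taken out counted in, in percent of the left-handed substrate and right-handed substrate together first charged, after cedar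

**Fast end.** The first reading of the epsilon run, 10 % at 0.333 d, gave the starting slope, with its scatter. That late level over that slope made a time constant of 0.833 d, and 8.0 d is 9.60 such constants, so I joined the two ends and took the curve as flat by then. Left-handed substrate in the epsilon run still read 32 %, so I guessed that the coupling partner was the limiting reagent.

**Partner yield.** The last reading of the epsilon run, with its scatter, gives 50.0 % for the partner yield, the left-handed product made per coupling partner charged. My number for 8.0 d was therefore 25.0 %. Alder, larch and ash bring no coupling partner, so I reckoned no gain from them. Cedar brings 100 % more, so I reckoned 25 points more, reaching 50.0 %.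

**Your forecast.** The forecast gave 27 %, 37 % after alder and 42 % after cedar, and chose cedar, on the ground of “a reversible coupling near equilibrium”. We agreed on the choice and parted on alder, where I held 25.0 %.

**The flask.** The flask gave 25.3 %, 25.3 % after alder and 46.3 % after cedar, so cedar added 21 points where the 50.0 % partner yield had promised 25 points.

    coupling partner → decomposed reagent (k = 2.50 × 10⁻⁴ min⁻¹, Ea = 108 kJ mol⁻¹)
    left-handed substrate ⇌ right-handed substrate (k = 5.20 × 10⁻⁴ min⁻¹, Ea = 96.0 kJ mol⁻¹)
    2 coupling partner → self-condensation product (k = 3.20 × 10⁻⁴ M⁻¹ min⁻¹, Ea = 67.0 kJ mol⁻¹)
    coupling partner + right-handed substrate → right-handed product (k = 2.70 × 10⁻⁴ M⁻¹ min⁻¹, Ea = 70.0 kJ mol⁻¹)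
    coupling partner + left-handed substrate → left-handed product (k = 0.00130 M⁻¹ min⁻¹, Ea = 70.0 kJ mol⁻¹)
    (constants at 25 °C)

In the flask at 0.416 d, coupling with left-handed substrate used coupling partner 2.1 times as fast as its passing into decomposed reagent. At 8.00 d the flask held 0 % of its coupling partner, with left-handed substrate at 34.4 %.

**Less partner.** With 0.32 M of coupling partner in the neighbouring flask, the partner yield gives 15.1 %. The computed result there is 16.7 %.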